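**Plan**

1. Cuts: (a) both aryl–carbonyl bonds of the quinone ring; (b) the allylic bond C1'–C3(ring), with C1'–C36' the side-chain carbons counted from the ring; (c) the two doubly allylic CH2–CH2 bonds C16'–C17' and C24'–C25' of the C45 chain.
2. Enabling feature: ring atoms C1(=O)–C2(CH3)=C3(R)–C4(=O) form a 1,4-dione flanked by an unsubstituted benzo ring. C1–C4 can therefore be drawn as the 2,5-bis(silyloxy)furan (bis-enol) of a 2-methyl-3-alkylsuccinic anhydride, and the benzo ring as benzyne. Their [4+2] adduct is a doubly ketalised 1,4-epoxide that collapses to the quinone at the correct oxidation level; benzyne is symmetric, so no regiochemistry arises.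
3. Chain assembly: (R)-citronellyl bromide → C15 dienol 5 (propargylation, Zr-catalysed methylalumination, CH2O). Compound 5 is used twice: as tail sulfone 7, and, after asymmetric hydrogenation to 8, as the source of C20 head 13 (second propargylation/methylalumination) and its terminal bromide 16. Then 16 + geranyl sulfone linchpin 19, then + 7, and one double desulfonylation give C45 alcohol 24.
4. Endgame and rings: allylic bromide 25 alkylates dimethyl 2-methylsuccinate; the temporary five-membered anhydride and furan rings (steps 21–22) serve as the diene template; the six-membered quinone ring is formed last (step 23) and the furan oxygen bridge and both silyl groups are lost.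
5. Stereochemistry: C11' and C31' are the stereocentre of (R)-citronellyl bromide; C7' is set by Ru(OAc)2[(S)-BINAP] hydrogenation of allylic alcohol 5. The 2' and 26' E-alkenes come from syn-carboalumination, the 14' and 22' E-alkenes from E-selective SeO2 oxidation, and the 18' E-alkene from geranyl bromide.

Key step: step 23

Remark: carbons that are stereocentres only for a time (the sulfone-bearing carbons of 20–22, both succinate carbons of 27–29, the bridgeheads of 33) are erased later, so these compounds are carried as mixtures and their SMILES leave those centres open.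

**Route**

Step 1
Reactants: 1 (R)-citronellyl bromide
Product: 3 (6S)-6,10-dimethylundec-9-en-1-yne, via silyl alkyne 2 (not isolated)
Conditions: MeC≡CSiMe3, n-BuLi, THF, −78 °C; then 1, DMPU, −78 °C to rt; then MeOH, K2CO3 (cat.), rt
Reagents that add atoms: 1-(trimethylsilyl)propyne CC#C[Si](C)(C)C
Why: SN2 alkylation of the propargylic lithium reagent of 1-(trimethylsilyl)propyne by the primary bromide, followed by K2CO3/MeOH cleavage of the C–Si bond in the same flask, should give the terminal alkyne with the citronellyl stereocentre untouched.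

Step 2
Reactants: 3 (6S)-6,10-dimethylundec-9-en-1-yne
Product: 5 (2E,7S)-3,7,11-trimethyldodeca-2,10-dien-1-ol, via alkenylalane 4 (not isolated)
Conditions: Me3Al, Cp2ZrCl2 (cat.), ClCH2CH2Cl, 0 °C to rt; then n-BuLi, THF/hexane, −78 °C; (CH2O)n, −78 °C to rt; aq. HCl work-up
Reagents that add atoms: trimethylaluminium C[Al](C)C; paraformaldehyde (as formaldehyde) C=O
Why: Zirconium-catalysed syn-methylalumination (Negishi carboalumination) puts methyl on the internal and aluminium on the terminal alkyne carbon, and the lithium alanate made with n-BuLi adds to formaldehyde with retention, so the 2,3-alkene should form as the E isomer while the remote trisubstituted alkene stays inert.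

Step 3
Reactants: 5 (2E,7S)-3,7,11-trimethyldodeca-2,10-dien-1-ol
Product: 7 [(2E,7S)-3,7,11-trimethyldodeca-2,10-dien-1-yl] phenyl sulfone, via allylic bromide 6 (not isolated)
Conditions: CBr4, PPh3, CH2Cl2, 0 °C; solvent exchange; PhSO2Na, DMF, rt
Reagents that add atoms: sodium benzenesulfinate [Na+].[O-]S(=O)c1ccccc1
Why: Appel bromination followed by SN2 S-alkylation of benzenesulfinate at the primary allylic carbon should give the E-allylic sulfone, which is also the thermodynamically preferred allylic isomer.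

Step 4
Reactants: 5 (2E,7S)-3,7,11-trimethyldodeca-2,10-dien-1-ol
Product: 8 (3R,7S)-3,7,11-trimethyldodec-10-en-1-ol
Conditions: H2 (100 atm), Ru(OAc)2[(S)-BINAP] (cat.), MeOH, 20 °C
Reagents that add atoms: none
Why: Noyori asymmetric hydrogenation of a geraniol-type allylic alcohol: hydroxyl-directed hydrogen delivery from the (S)-BINAP ruthenium catalyst to one face of the E-2,3-alkene should set the new methyl stereocentre as 3R under catalyst control (the sense that gives (R)-citronellol from geraniol), and the isolated 10,11-alkene is not reduced.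

Step 5
Reactants: 8 (3R,7S)-3,7,11-trimethyldodec-10-en-1-ol
Product: 9 (6S,10R)-12-bromo-2,6,10-trimethyldodec-2-ene
Conditions: CBr4, PPh3, CH2Cl2, 0 °C
Reagents that add atoms: carbon tetrabromide BrC(Br)(Br)Br
Why: Appel reaction: the alkoxyphosphonium ion of the primary alcohol is displaced by bromide (SN2) without effect on the stereocentres or the trisubstituted alkene.

Step 6
Reactants: 9 (6S,10R)-12-bromo-2,6,10-trimethyldodec-2-ene
Product: 11 (6R,10S)-6,10,14-trimethylpentadec-13-en-1-yne, via silyl alkyne 10 (not isolated)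
Conditions: MeC≡CSiMe3, n-BuLi, THF, −78 °C; then 9, DMPU, −78 °C to rt; then MeOH, K2CO3 (cat.), rt
Reagents that add atoms: 1-(trimethylsilyl)propyne CC#C[Si](C)(C)C
Why: The same propargylic SN2 alkylation and C–Si cleavage as in step 1 should add the three carbons C2'–C4' as a terminal alkyne.

Step 7
Reactants: 11 (6R,10S)-6,10,14-trimethylpentadec-13-en-1-yne
Product: 13 (2E,7R,11S)-3,7,11,15-tetramethylhexadeca-2,14-dien-1-ol, via alkenylalane 12 (not isolated)
Conditions: Me3Al, Cp2ZrCl2 (cat.), ClCH2CH2Cl, 0 °C to rt; then n-BuLi, THF/hexane, −78 °C; (CH2O)n, −78 °C to rt; aq. HCl work-up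
Reagents that add atoms: trimethylaluminium C[Al](C)C; paraformaldehyde (as formaldehyde) C=O
Why: Negishi carboalumination and formaldehyde trapping as in step 2 should give the 2E-allylic alcohol, which fixes the geometry of the alkene next to the future quinone.

Step 8
Reactants: 13 (2E,7R,11S)-3,7,11,15-tetramethylhexadeca-2,14-dien-1-ol
Product: 14 tert-butyldimethylsilyl ether of 13
Conditions: TBSCl, imidazole, DMF, rt
Reagents that add atoms: tert-butyldimethylsilyl chloride CC(C)(C)[Si](C)(C)Cl
Why: Standard silylation of a primary allylic alcohol; the silyl ether should tolerate SeO2, sulfonyl carbanions and LiEt3BH in steps 9–16.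

Step 9
Reactants: 14 tert-butyldimethylsilyl ether of 13
Product: 15 (2E,6S,10R,14E)-16-[(tert-butyldimethylsilyl)oxy]-2,6,10,14-tetramethylhexadeca-2,14-dien-1-ol
Conditions: SeO2 (cat.), t-BuOOH, salicylic acid (cat.), CH2Cl2, 0 °C to rt
Reagents that add atoms: tert-butyl hydroperoxide CC(C)(C)OO (terminal oxidant); selenium dioxide O=[Se]=O (transfers the oxygen)
Why: SeO2-catalysed allylic oxidation (ene reaction, then [2,3]-sigmatropic shift) should attack the electron-rich terminal isopropylidene group at its E-methyl, because the 2,3-alkene is deactivated by the allylic silyloxy group, and so give the E-allylic alcohol.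

Step 10
Reactants: 15 terminal allylic alcohol
Product: 16 {[(2E,7R,11S,14E)-16-bromo-3,7,11,15-tetramethylhexadeca-2,14-dien-1-yl]oxy}(tert-butyl)dimethylsilane
Conditions: CBr4, PPh3, CH2Cl2, −20 °C
Reagents that add atoms: carbon tetrabromide BrC(Br)(Br)Br
Why: Appel reaction on the primary allylic alcohol under neutral conditions should keep the E geometry and the silyl ether.

Step 11
Reactants: 17 geranyl bromide
Product: 18 geranyl phenyl sulfone
Conditions: PhSO2Na, DMF, rt
Reagents that add atoms: sodium benzenesulfinate [Na+].[O-]S(=O)c1ccccc1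
Why: SN2 S-alkylation of benzenesulfinate by a primary allylic bromide should give the E-allylic sulfone.

Step 12
Reactants: 18 geranyl phenyl sulfone
Product: 19 (2E,6E)-2,6-dimethyl-8-(phenylsulfonyl)octa-2,6-dien-1-ol
Conditions: SeO2 (cat.), t-BuOOH, salicylic acid (cat.), CH2Cl2, 0 °C to rt
Reagents that add atoms: tert-butyl hydroperoxide CC(C)(C)OO (terminal oxidant); selenium dioxide O=[Se]=O (transfers the oxygen)
Why: SeO2-catalysed allylic oxidation as in step 9 should be selective for the E-methyl of the terminal isopropylidene group, because the 2,3-alkene is deactivated by the sulfonyl group.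

Step 13
Reactants: 19 hydroxy sulfone linchpin, 16 head allylic bromide
Product: 20 C30 hydroxy sulfone (C16'–C17' bond formed; mixture of epimers at the sulfone carbon)
Conditions: 19, n-BuLi (2.1 equiv), THF/DMPU, −78 °C; then 16, −78 to −40 °C; H2O quench
Reagents that add atoms: none
Why: Alkylation of an α-sulfonyl carbanion: the O,C-dianion of 19 should react at its far more nucleophilic sulfonyl carbanion, at the carbon α to sulfur, with the primary allylic bromide in an SN2 reaction that keeps all alkene geometries; the new sulfone-bearing stereocentre is uncontrolled and is removed in step 16.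

Step 14
Reactants: 20 C30 hydroxy sulfone
Product: 21 C30 allylic bromide
Conditions: CBr4, PPh3, CH2Cl2, −20 °C
Reagents that add atoms: carbon tetrabromide BrC(Br)(Br)Br
Why: Appel reaction of the primary allylic alcohol; sulfone and silyl ether are inert under these neutral conditions.

Step 15
Reactants: 7 tail sulfone, 21 C30 allylic bromide
Product: 22 C45 bis-sulfone silyl ether (C24'–C25' bond formed; mixture of epimers at both sulfone carbons)
Conditions: 7, n-BuLi, THF/DMPU, −78 °C; then 21, −78 to −40 °C
Reagents that add atoms: none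
Why: Alkylation of an α-sulfonyl carbanion (SN2 at the primary allylic bromide): the lithio derivative of 7 is a weaker base than the anion that would arise from the tertiary sulfonyl C–H of 21, so substitution should outrun proton transfer; the second sulfone-bearing stereocentre is again temporary.

Step 16
Reactants: 22 C45 bis-sulfone silyl ether
Product: 23 tert-butyldimethylsilyl ether of the C45 alcohol
Conditions: LiEt3BH, PdCl2(dppp) (cat.), THF, 0 °C
Reagents that add atoms: none
Why: Palladium-catalysed reductive desulfonylation of allylic sulfones: zerovalent palladium formed in the flask ionises each allylic C–S bond to a π-allyl complex, and hydride from LiEt3BH is delivered to the less substituted (secondary) terminus, so the 18',19'- and 26',27'-alkenes should stay in place with E geometry.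

Step 17
Reactants: 23 silyl ether of the C45 alcohol
Product: 24 (2E,7R,11S,14E,18E,22E,26E,31S)-3,7,11,15,19,23,27,31,35-nonamethylhexatriaconta-2,14,18,22,26,34-hexaen-1-ol
Conditions: Bu4NF, THF, 0 °C to rt
Reagents that add atoms: none
Why: Fluoride-mediated cleavage of the silyl ether (Si–F bond formation) should free the primary allylic alcohol without touching the alkenes.

Step 18
Reactants: 24 C45 allylic alcohol
Product: 25 C45 (2E)-allylic bromide
Conditions: CBr4, PPh3, CH2Cl2, −20 °C; used at once
Reagents that add atoms: carbon tetrabromide BrC(Br)(Br)Br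
Why: Appel reaction of the primary allylic alcohol under neutral conditions should keep the 2E geometry.

Step 19
Reactants: 25 C45 allylic bromide, 26 dimethyl 2-methylsuccinate (racemic)
Product: 27 dimethyl 2-methyl-3-(C45 chain)succinate (mixture of diastereomers)
Conditions: 26 (excess), LiN(i-Pr)2, THF, −78 °C; then 25, DMPU, −78 to −20 °C
Reagents that add atoms: none
Why: Kinetic deprotonation of 26 should take place at the unsubstituted methylene, and the ester enolate is alkylated by the primary allylic bromide in an SN2 reaction that keeps the 2'E geometry; the two succinate stereocentres are not controlled because both become sp2 in step 22.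

Step 20
Reactants: 27 succinate diester
Product: 28 2-methyl-3-(C45 chain)succinic acid
Conditions: LiOH, THF/MeOH/H2O, 50 °C; then aq. HCl to pH 3, 0 °C
Reagents that add atoms: lithium hydroxide [Li+].[OH-]
Why: Saponification of both methyl esters by acyl substitution; epimerisation at the succinate carbons is of no consequence and the polyene should survive base and a brief cold acidification.

Step 21
Reactants: 28 succinic acid
Product: 29 3-methyl-4-(C45 chain)succinic anhydride
Conditions: Ac2O, toluene, 70 °C; evaporate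
Reagents that add atoms: none
Why: Cyclodehydration of a 1,4-diacid through the mixed anhydride (five-membered ring closure by acyl substitution) is easy for both diastereomers, and neutral Ac2O should leave the trisubstituted alkenes untouched.

Step 22
Reactants: 29 succinic anhydride
Product: 30 2,5-bis(tert-butyldimethylsilyloxy)-3-methyl-4-(C45 chain)furan
Conditions: TBSOTf, Et3N, CH2Cl2, 0 °C to rt; non-aqueous work-up (pentane, filtration), used directly
Reagents that add atoms: tert-butyldimethylsilyl trifluoromethanesulfonate CC(C)(C)[Si](C)(C)OS(=O)(=O)C(F)(F)F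
Why: Twofold soft enolisation and O-silylation (silyl ketene acetal formation) of the anhydride: the second enolisation is driven by aromatisation to the furan, which removes both temporary succinate stereocentres and creates the cyclic 1,4-dioxygenated diene.

Step 23
Reactants: 30 bis(silyloxy)furan, 31 2-iodophenyl trifluoromethanesulfonate
Product: 34 2-methyl-3-[(2E,7R,11S,14E,18E,22E,26E,31S)-3,7,11,15,19,23,27,31,35-nonamethylhexatriaconta-2,14,18,22,26,34-hexaen-1-yl]naphthalene-1,4-dione, via benzyne 32 (not isolated), via bridged cycloadduct 33 (not isolated)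
Conditions: 30 and 31 in THF, n-BuLi (slow addition), −78 °C, then to −20 °C; then Et3N·3HF, THF, 0 °C
Reagents that add atoms: none
Why: Iodine–lithium exchange on 31 at −78 °C and loss of LiOTf from the 2-lithioaryl triflate release benzyne 32, which is trapped in a concerted suprafacial [4+2] cycloaddition by the s-cis-locked, very electron-rich diene of furan 30 (C2=C3–C4=C5, both termini oxygenated), forming both aryl–carbon bonds at once and giving the 1,4-epoxy-1,4-bis(silyloxy)-1,4-dihydronaphthalene 33. The closest known reaction types are the aryne–furan Diels–Alder reaction (including 2-alkoxyfurans with arynes generated from 2-iodoaryl triflates and n-BuLi) and the use of 2,5-bis(silyloxy)furans from succinic anhydrides as quinone synthons towards alkyne dienophiles. The new six-membered carbocycle is closed by this intermolecular [4+2] mode; the furan oxygen becomes a one-atom bridge whose two bridgehead carbons are each a silyl ketal, so fluoride-induced collapse opens the bridge and should deliver the 1,4-dione without any redox step. The two bridgehead stereocentres of 33 are transient and vanish on collapse, and no regiochemical question arises because benzyne is symmetric. The selectivity needed is periselectivity for [4+2] at the furan over [2+2] or ene reactions at the six trisubstituted side-chain alkenes and over attack of n-BuLi on silicon; it is secured by the much higher reactivity of the cyclic bis(ketene acetal) diene, by the fully substituted C3 and C4 (which hinder stepwise arylation) and by slow addition of n-BuLi at −78 °C to a solution that already holds both partners.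

**Compound list**

1 | (R)-citronellyl bromide, (6R)-8-bromo-2,6-dimethyloct-2-ene | CC(C)=CCC[C@@H](C)CCBr | starting material
2 | trimethyl[(6S)-6,10-dimethylundec-9-en-1-yn-1-yl]silane | CC(C)=CCC[C@@H](C)CCCC#C[Si](C)(C)C | intermediate
3 | (6S)-6,10-dimethylundec-9-en-1-yne | CC(C)=CCC[C@@H](C)CCCC#C | intermediate
4 | dimethyl[(1E,6S)-2,6,10-trimethylundeca-1,9-dien-1-yl]alane | CC(C)=CCC[C@@H](C)CCC/C(C)=C/[Al](C)C | intermediate
5 | (2E,7S)-3,7,11-trimethyldodeca-2,10-dien-1-ol | CC(C)=CCC[C@@H](C)CCC/C(C)=C/CO | intermediate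
6 | (2E,7S)-1-bromo-3,7,11-trimethyldodeca-2,10-diene | CC(C)=CCC[C@@H](C)CCC/C(C)=C/CBr | intermediate
7 | [(2E,7S)-3,7,11-trimethyldodeca-2,10-dien-1-yl] phenyl sulfone | CC(C)=CCC[C@@H](C)CCC/C(C)=C/CS(=O)(=O)c1ccccc1 | intermediate
8 | (3R,7S)-3,7,11-trimethyldodec-10-en-1-ol | CC(C)=CCC[C@@H](C)CCC[C@@H](C)CCO | intermediate
9 | (6S,10R)-12-bromo-2,6,10-trimethyldodec-2-ene | CC(C)=CCC[C@@H](C)CCC[C@@H](C)CCBr | intermediate
10 | trimethyl[(6R,10S)-6,10,14-trimethylpentadec-13-en-1-yn-1-yl]silane | CC(C)=CCC[C@@H](C)CCC[C@@H](C)CCCC#C[Si](C)(C)C | intermediate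
11 | (6R,10S)-6,10,14-trimethylpentadec-13-en-1-yne | CC(C)=CCC[C@@H](C)CCC[C@@H](C)CCCC#C | intermediate
12 | dimethyl[(1E,6R,10S)-2,6,10,14-tetramethylpentadeca-1,13-dien-1-yl]alane | CC(C)=CCC[C@@H](C)CCC[C@@H](C)CCC/C(C)=C/[Al](C)C | intermediate
13 | (2E,7R,11S)-3,7,11,15-tetramethylhexadeca-2,14-dien-1-ol | CC(C)=CCC[C@@H](C)CCC[C@@H](C)CCC/C(C)=C/CO | intermediate
14 | tert-butyldimethyl{[(2E,7R,11S)-3,7,11,15-tetramethylhexadeca-2,14-dien-1-yl]oxy}silane | CC(C)=CCC[C@@H](C)CCC[C@@H](C)CCC/C(C)=C/CO[Si](C)(C)C(C)(C)C | intermediate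
15 | (2E,6S,10R,14E)-16-[(tert-butyldimethylsilyl)oxy]-2,6,10,14-tetramethylhexadeca-2,14-dien-1-ol | OC/C(C)=C/CC[C@@H](C)CCC[C@@H](C)CCC/C(C)=C/CO[Si](C)(C)C(C)(C)C | intermediate
16 | {[(2E,7R,11S,14E)-16-bromo-3,7,11,15-tetramethylhexadeca-2,14-dien-1-yl]oxy}(tert-butyl)dimethylsilane | BrC/C(C)=C/CC[C@@H](C)CCC[C@@H](C)CCC/C(C)=C/CO[Si](C)(C)C(C)(C)C | intermediate
17 | geranyl bromide, (2E)-1-bromo-3,7-dimethylocta-2,6-diene | CC(C)=CCC/C(C)=C/CBr | starting material
18 | geranyl phenyl sulfone, [(2E)-3,7-dimethylocta-2,6-dien-1-yl] phenyl sulfone | CC(C)=CCC/C(C)=C/CS(=O)(=O)c1ccccc1 | intermediate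
19 | (2E,6E)-2,6-dimethyl-8-(phenylsulfonyl)octa-2,6-dien-1-ol | OC/C(C)=C/CC/C(C)=C/CS(=O)(=O)c1ccccc1 | intermediate
20 | (2E,6E,10E,14S,18R,22E)-24-[(tert-butyldimethylsilyl)oxy]-2,6,10,14,18,22-hexamethyl-8-(phenylsulfonyl)tetracosa-2,6,10,22-tetraen-1-ol (C8 epimers) | OC/C(C)=C/CC/C(C)=C/C(S(=O)(=O)c1ccccc1)C/C(C)=C/CC[C@@H](C)CCC[C@@H](C)CCC/C(C)=C/CO[Si](C)(C)C(C)(C)C | intermediate
21 | {[(2E,7R,11S,14E,18E,22E)-24-bromo-3,7,11,15,19,23-hexamethyl-17-(phenylsulfonyl)tetracosa-2,14,18,22-tetraen-1-yl]oxy}(tert-butyl)dimethylsilane (C17 epimers) | BrC/C(C)=C/CC/C(C)=C/C(S(=O)(=O)c1ccccc1)C/C(C)=C/CC[C@@H](C)CCC[C@@H](C)CCC/C(C)=C/CO[Si](C)(C)C(C)(C)C | intermediate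
22 | tert-butyldimethyl{[(2E,7R,11S,14E,18E,22E,26E,31S)-3,7,11,15,19,23,27,31,35-nonamethyl-17,25-bis(phenylsulfonyl)hexatriaconta-2,14,18,22,26,34-hexaen-1-yl]oxy}silane (C17/C25 epimers) | CC(C)=CCC[C@@H](C)CCC/C(C)=C/C(S(=O)(=O)c1ccccc1)C/C(C)=C/CC/C(C)=C/C(S(=O)(=O)c1ccccc1)C/C(C)=C/CC[C@@H](C)CCC[C@@H](C)CCC/C(C)=C/CO[Si](C)(C)C(C)(C)C | intermediate
23 | tert-butyldimethyl{[(2E,7R,11S,14E,18E,22E,26E,31S)-3,7,11,15,19,23,27,31,35-nonamethylhexatriaconta-2,14,18,22,26,34-hexaen-1-yl]oxy}silane | CC(C)=CCC[C@@H](C)CCC/C(C)=C/CC/C(C)=C/CC/C(C)=C/CC/C(C)=C/CC[C@@H](C)CCC[C@@H](C)CCC/C(C)=C/CO[Si](C)(C)C(C)(C)C | intermediate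
24 | (2E,7R,11S,14E,18E,22E,26E,31S)-3,7,11,15,19,23,27,31,35-nonamethylhexatriaconta-2,14,18,22,26,34-hexaen-1-ol | CC(C)=CCC[C@@H](C)CCC/C(C)=C/CC/C(C)=C/CC/C(C)=C/CC/C(C)=C/CC[C@@H](C)CCC[C@@H](C)CCC/C(C)=C/CO | intermediate
25 | (2E,7R,11S,14E,18E,22E,26E,31S)-1-bromo-3,7,11,15,19,23,27,31,35-nonamethylhexatriaconta-2,14,18,22,26,34-hexaene | CC(C)=CCC[C@@H](C)CCC/C(C)=C/CC/C(C)=C/CC/C(C)=C/CC/C(C)=C/CC[C@@H](C)CCC[C@@H](C)CCC/C(C)=C/CBr | intermediate
26 | dimethyl 2-methylbutanedioate (dimethyl 2-methylsuccinate, racemic) | COC(=O)CC(C)C(=O)OC | starting material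
27 | dimethyl 2-methyl-3-[(2E,7R,11S,14E,18E,22E,26E,31S)-3,7,11,15,19,23,27,31,35-nonamethylhexatriaconta-2,14,18,22,26,34-hexaen-1-yl]butanedioate (C2/C3 diastereomers) | CC(C)=CCC[C@@H](C)CCC/C(C)=C/CC/C(C)=C/CC/C(C)=C/CC/C(C)=C/CC[C@@H](C)CCC[C@@H](C)CCC/C(C)=C/CC(C(=O)OC)C(C)C(=O)OC | intermediate
28 | 2-methyl-3-[(2E,7R,11S,14E,18E,22E,26E,31S)-3,7,11,15,19,23,27,31,35-nonamethylhexatriaconta-2,14,18,22,26,34-hexaen-1-yl]butanedioic acid (C2/C3 diastereomers) | CC(C)=CCC[C@@H](C)CCC/C(C)=C/CC/C(C)=C/CC/C(C)=C/CC/C(C)=C/CC[C@@H](C)CCC[C@@H](C)CCC/C(C)=C/CC(C(=O)O)C(C)C(=O)O | intermediate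
29 | 3-methyl-4-[(2E,7R,11S,14E,18E,22E,26E,31S)-3,7,11,15,19,23,27,31,35-nonamethylhexatriaconta-2,14,18,22,26,34-hexaen-1-yl]oxolane-2,5-dione (C3/C4 diastereomers) | CC(C)=CCC[C@@H](C)CCC/C(C)=C/CC/C(C)=C/CC/C(C)=C/CC/C(C)=C/CC[C@@H](C)CCC[C@@H](C)CCC/C(C)=C/CC1C(C)C(=O)OC1=O | intermediate
30 | 2,5-bis[(tert-butyldimethylsilyl)oxy]-3-methyl-4-[(2E,7R,11S,14E,18E,22E,26E,31S)-3,7,11,15,19,23,27,31,35-nonamethylhexatriaconta-2,14,18,22,26,34-hexaen-1-yl]furan | CC(C)=CCC[C@@H](C)CCC/C(C)=C/CC/C(C)=C/CC/C(C)=C/CC/C(C)=C/CC[C@@H](C)CCC[C@@H](C)CCC/C(C)=C/Cc1c(C)c(O[Si](C)(C)C(C)(C)C)oc1O[Si](C)(C)C(C)(C)C | intermediate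
31 | 2-iodophenyl trifluoromethanesulfonate | FC(F)(F)S(=O)(=O)Oc1ccccc1I | starting material
32 | benzyne (cyclohexa-1,3-dien-5-yne) | C1=CC#CC=C1 | intermediate
33 | 1,4-bis[(tert-butyldimethylsilyl)oxy]-2-methyl-3-[(2E,7R,11S,14E,18E,22E,26E,31S)-3,7,11,15,19,23,27,31,35-nonamethylhexatriaconta-2,14,18,22,26,34-hexaen-1-yl]-1,4-dihydro-1,4-epoxynaphthalene (bridgehead diastereomers) | CC(C)=CCC[C@@H](C)CCC/C(C)=C/CC/C(C)=C/CC/C(C)=C/CC/C(C)=C/CC[C@@H](C)CCC[C@@H](C)CCC/C(C)=C/CC1=C(C)C2(O[Si](C)(C)C(C)(C)C)OC1(O[Si](C)(C)C(C)(C)C)c1ccccc12 | intermediate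
34 | 2-methyl-3-[(2E,7R,11S,14E,18E,22E,26E,31S)-3,7,11,15,19,23,27,31,35-nonamethylhexatriaconta-2,14,18,22,26,34-hexaen-1-yl]naphthalene-1,4-dione | CC(C)=CCC[C@@H](C)CCC/C(C)=C/CC/C(C)=C/CC/C(C)=C/CC/C(C)=C/CC[C@@H](C)CCC[C@@H](C)CCC/C(C)=C/CC1=C(C)C(=O)c2ccccc2C1=O | target

**Step count and risks**

Total step count: 23. Longest linear sequence: 20 steps (steps 1, 2, 4–10 and 13–23, from 1).

Steps most likely to fail:

1. Step 23. The aryne may be consumed by addition of n-BuLi, by ene reaction at the side-chain alkenes, or by stepwise arylation or [2+2] addition at a ketene acetal carbon; the silyl ketene acetals may also be cleaved before cycloaddition. The fallback gives up ring construction and introduces the naphthalene intact; it sets out from 25 and returns at 34. Commercial 1,4-dimethoxy-2-methylnaphthalene would be brominated (NBS, MeCN) to 2-bromo-1,4-dimethoxy-3-methylnaphthalene F1. Bromine–lithium exchange (n-BuLi, THF, −78 °C) and transmetalation with CuBr·SMe2 would give the arylcopper reagent, which is allylated by 25 in an SN2 reaction to 1,4-dimethoxy-2-methyl-3-(C45 chain)naphthalene F2. Oxidative demethylation with (NH4)2Ce(NO3)6 in MeCN/H2O at 0 °C would then give 34.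

2. Step 13. The alkoxide of the dianion may compete by O-alkylation or by base-induced elimination of the allylic bromide, or the second deprotonation may be incomplete. The fallback masks the hydroxyl and works through a monoanion; it sets out from 19 (with 16) and returns at 20. Compound 19 would be converted to its triethylsilyl ether F3 (Et3SiCl, imidazole, CH2Cl2). The monolithio sulfone of F3 (n-BuLi, THF, −78 °C) would be alkylated with 16 to the doubly silylated C30 sulfone F4. The primary allylic triethylsilyl ether would then be cleaved selectively in the presence of the tert-butyldimethylsilyl ether (pyridinium p-toluenesulfonate, MeOH, 0 °C) to give 20.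

3. Step 19. Enolisation of 26 may not be regioselective (methine versus methylene), and the succinate enolate may undergo Claisen-type self-condensation faster than it is alkylated by the hindered C45 bromide. The fallback is a malonic ester synthesis with unambiguous regiochemistry; it sets out from 25 and returns at 28. Triethyl propane-1,1,2-tricarboxylate F5 (from diethyl malonate, NaOEt and ethyl 2-bromopropanoate) would be deprotonated with NaH in THF/DMF at its only malonate C–H and alkylated with 25 to triethyl 1-(C45 chain)propane-1,1,2-tricarboxylate F6. Saponification (KOH, aq. EtOH, 60 °C; cold acidification) would give 1-(C45 chain)propane-1,1,2-tricarboxylic acid F7, and its decarboxylation (pyridine, 100 °C) would give diacid 28.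

Further compounds
F1 | step 23 | 2-bromo-1,4-dimethoxy-3-methylnaphthalene | COc1c(Br)c(C)c(OC)c2ccccc12
F2 | step 23 | 1,4-dimethoxy-2-methyl-3-[(2E,7R,11S,14E,18E,22E,26E,31S)-3,7,11,15,19,23,27,31,35-nonamethylhexatriaconta-2,14,18,22,26,34-hexaen-1-yl]naphthalene | CC(C)=CCC[C@@H](C)CCC/C(C)=C/CC/C(C)=C/CC/C(C)=C/CC/C(C)=C/CC[C@@H](C)CCC[C@@H](C)CCC/C(C)=C/Cc1c(C)c(OC)c2ccccc2c1OC
F3 | step 13 | triethyl{[(2E,6E)-2,6-dimethyl-8-(phenylsulfonyl)octa-2,6-dien-1-yl]oxy}silane | CC[Si](CC)(CC)OC/C(C)=C/CC/C(C)=C/CS(=O)(=O)c1ccccc1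
F4 | step 13 | triethylsilyl ether of 20 (C8 epimers) | CC[Si](CC)(CC)OC/C(C)=C/CC/C(C)=C/C(S(=O)(=O)c1ccccc1)C/C(C)=C/CC[C@@H](C)CCC[C@@H](C)CCC/C(C)=C/CO[Si](C)(C)C(C)(C)C
F5 | step 19 | triethyl propane-1,1,2-tricarboxylate | CCOC(=O)C(C(=O)OCC)C(C)C(=O)OCC
F6 | step 19 | triethyl 1-[(2E,7R,11S,14E,18E,22E,26E,31S)-3,7,11,15,19,23,27,31,35-nonamethylhexatriaconta-2,14,18,22,26,34-hexaen-1-yl]propane-1,1,2-tricarboxylate | CC(C)=CCC[C@@H](C)CCC/C(C)=C/CC/C(C)=C/CC/C(C)=C/CC/C(C)=C/CC[C@@H](C)CCC[C@@H](C)CCC/C(C)=C/CC(C(=O)OCC)(C(=O)OCC)C(C)C(=O)OCC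
F7 | step 19 | 1-[(2E,7R,11S,14E,18E,22E,26E,31S)-3,7,11,15,19,23,27,31,35-nonamethylhexatriaconta-2,14,18,22,26,34-hexaen-1-yl]propane-1,1,2-tricarboxylic acid | CC(C)=CCC[C@@H](C)CCC/C(C)=C/CC/C(C)=C/CC/C(C)=C/CC/C(C)=C/CC[C@@H](C)CCC[C@@H](C)CCC/C(C)=C/CC(C(=O)O)(C(=O)O)C(C)C(=O)O
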